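## Retrosynthetic overview

1. Last step: an acyclic α-methyl-α-diazo ketone is closed to both carbocycles by a cobalt metalloradical bicyclization. The cobalt-bound α-keto radical at C1 adds 5-exo to C5 (cyclopentanone), and the C6 radical then closes C1–C6 (cyclopropane).
2. The diazo ketone comes from a keto acid and diazoethane. The keto acid comes from an Ireland–Claisen rearrangement (C3–C4 bond) of the propanoate of a syn aldol, which relays the aldol stereo-pair into C3 and C4 and keeps the side-chain centre.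
3. The aldol joins pentan-3-one to a pyronyl dienal, made by Heck coupling of methacrolein with a pyronyl vinyl iodide.
4. The α-methoxy-γ-pyrone is built first (β-keto ester dianion acylation, lactonisation, O-methylation).
5. Ring order: pyrone, then cyclopentanone, then cyclopropane (the last two in the same step).

Assumption and notation: (E)-3-iodo-2-methylprop-2-enoic acid and N-ethyl-N-nitrosourea are taken as purchasable. C1–C6 are the bicyclo[3.1.0]hexan-2-one positions of the target, and Pyr = 6-methoxy-3,5-dimethyl-4-oxo-4H-pyran-2-yl.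

## Route

Step 1
Reactants: 1 pentan-3-one; 2 dimethyl carbonate
Product: 3 methyl 2-methyl-3-oxopentanoate (racemic)
Conditions: NaH (2.2 equiv), THF, reflux; aq. HCl
Reagents that add atoms: none
Why: Claisen-type C-carbomethoxylation of the ketone enolate, pulled to completion by deprotonation of the β-keto ester product; the new stereocentre is labile and is erased in step 3.

Step 2
Reactants: 3 methyl 2-methyl-3-oxopentanoate; 4 (E)-3-iodo-2-methylprop-2-enoic acid
Product: 6 methyl (E)-7-iodo-2,4,6-trimethyl-3,5-dioxohept-6-enoate, via acyl imidazolide 5 (not isolated)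
Conditions: 4, CDI, THF, rt; separately 3 (3.3 equiv), NaH, THF, 0 °C, then n-BuLi, −78 °C; add the solution of 5, −78 → 0 °C; aq. HCl
Reagents that add atoms: none
Why: Weiler dianion acylation, in which the γ-carbanion of the β-keto ester dianion attacks the acyl imidazole at carbon (the extra dianion is spent as base on imidazole and on the acidic product) while the vinyl iodide keeps its E geometry; the two new centres are enolisable and become sp2 in step 3.

Step 3
Reactants: 6 methyl (E)-7-iodo-2,4,6-trimethyl-3,5-dioxohept-6-enoate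
Product: 7 4-hydroxy-6-[(E)-1-iodoprop-1-en-2-yl]-3,5-dimethyl-2H-pyran-2-one
Conditions: DBU, PhMe, 80 °C; aq. HCl
Reagents that add atoms: none
Why: base-mediated enol lactonisation (attack of the terminal enol oxygen on the methyl ester, 6-exo-trig) gives the stabilised 4-hydroxy-2-pyranone; no stereocentre is formed.

Step 4
Reactants: 7 4-hydroxy-6-[(E)-1-iodoprop-1-en-2-yl]-3,5-dimethyl-2H-pyran-2-one
Product: 8 2-[(E)-1-iodoprop-1-en-2-yl]-6-methoxy-3,5-dimethyl-4H-pyran-4-one
Conditions: MeOTf, CH2Cl2, rt; aq. NaHCO3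
Reagents that add atoms: methyl trifluoromethanesulfonate, COS(=O)(=O)C(F)(F)F
Why: O-methylation of the vinylogous acid by a hard methylating agent takes place at the more basic lactone carbonyl oxygen, and loss of the 4-OH proton then gives the 2-methoxy-4-pyranone and not the 4-methoxy-2-pyranone; no stereocentre is formed.

Step 5
Reactants: 8 2-[(E)-1-iodoprop-1-en-2-yl]-6-methoxy-3,5-dimethyl-4H-pyran-4-one; 9 2-methylprop-2-enal
Product: 10 (2E,4E)-2-methyl-5-Pyr-hexa-2,4-dienal
Conditions: Pd(OAc)2 (5 mol %), Bu4NCl, NaHCO3, DMF, 50 °C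
Reagents that add atoms: none
Why: Heck reaction under Jeffery conditions, in which syn-carbopalladation at the CH2 terminus of methacrolein and β-hydride elimination into conjugation give the 2E,4E-dienal with the E geometry of the vinyl iodide retained.

Step 6
Reactants: 1 pentan-3-one; 10 (2E,4E)-2-methyl-5-Pyr-hexa-2,4-dienal
Product: 11 (4R,5R,6E,8E)-5-hydroxy-4,6-dimethyl-9-Pyr-deca-6,8-dien-3-one
Conditions: (+)-Ipc2BOTf (from (−)-α-pinene), i-Pr2NEt, CH2Cl2, −78 °C; 10, −78 → −20 °C; H2O2, MeOH, pH 7 buffer, 0 °C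
Reagents that add atoms: none
Why: Paterson aldol, in which the Z-enol diisopinocampheylborinate reacts through a chair Zimmerman–Traxler transition state (syn) and the Ipc ligands direct attack to the Re face of the enal, setting 4R and 5R (about 90% ee expected, to be raised by recrystallisation of 11 or of a chiral amine salt of 16).

Step 7
Reactants: 11 (4R,5R,6E,8E)-5-hydroxy-4,6-dimethyl-9-Pyr-deca-6,8-dien-3-one; 12 propanoyl chloride
Product: 13 (4R,5R,6E,8E)-4,6-dimethyl-3-oxo-9-Pyr-deca-6,8-dien-5-yl propanoate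
Conditions: pyridine, DMAP (cat.), CH2Cl2, 0 °C
Reagents that add atoms: none
Why: DMAP-catalysed O-acylation of the secondary allylic alcohol at 0 °C, too mild for retro-aldol or β-elimination; no new stereocentre is formed.

Step 8
Reactants: 13 (4R,5R,6E,8E)-4,6-dimethyl-3-oxo-9-Pyr-deca-6,8-dien-5-yl propanoate
Product: 16 (2S,3R,4E,6R)-2,4,6-trimethyl-7-oxo-3-[(E)-2-Pyr-prop-1-en-1-yl]non-4-enoic acid, via bis-silyl ketene acetal 14 (not isolated), via rearranged silyl ester 15 (not isolated)
Conditions: LiN(iPr)2 (2.5 equiv), Me3SiCl (6 equiv, present from the start), THF, −78 °C, 13 added last; then rt → 45 °C; 1 M HCl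
Reagents that add atoms: none
Why: Ireland–Claisen rearrangement, in which kinetic deprotonation with in situ silylation masks the ketone as its less substituted enol silane (so no enolate can expel the β-acyloxy group) and converts the propanoate into the E silyl ketene acetal (methyl cis to the allylic oxygen), which rearranges through a chair with the carbinol substituent equatorial, so that the 5R centre of 13 is relayed into 3R and 2S of 16, the new trisubstituted alkene is E and the untouched 4R centre becomes 6R.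

Step 9
Reactants: 16 (2S,3R,4E,6R)-2,4,6-trimethyl-7-oxo-3-[(E)-2-Pyr-prop-1-en-1-yl]non-4-enoic acid; 17 N-ethyl-N-nitrosourea
Product: 20 (4S,5R,6E,8R)-2-diazo-4,6,8-trimethyl-5-[(E)-2-Pyr-prop-1-en-1-yl]undec-6-ene-3,9-dione, via acid chloride 18 (not isolated), via diazoethane 19 (not isolated)
Conditions: 16, 1-chloro-N,N,2-trimethylprop-1-en-1-amine, CH2Cl2, 0 °C; 17, 40% aq. KOH, Et2O, 0 °C, ether layer dried over KOH (3 equiv of 19); solution of 18 into 19, Et2O, −20 → 0 °C
Reagents that add atoms: none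
Why: Arndt–Eistert-type acylation of diazoethane by an acid chloride made under neutral, base-free conditions (no ketene, so no epimerisation next to either carbonyl), with a second equivalent of diazoethane scavenging HCl; no new stereocentre is formed.

Step 10
Reactants: 20 (4S,5R,6E,8R)-2-diazo-4,6,8-trimethyl-5-[(E)-2-Pyr-prop-1-en-1-yl]undec-6-ene-3,9-dione
Product: 21 (1S,3S,4R,5S,6S)-1,3,6-trimethyl-4-[(2E,4R)-4-methyl-5-oxohept-2-en-2-yl]-6-Pyr-bicyclo[3.1.0]hexan-2-one
Conditions: Co(TPP) (5 mol %; TPP = 5,10,15,20-tetraphenylporphyrinate), PhMe, 60 °C, slow addition of 20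
Reagents that add atoms: none
Why: Proposed new method: Co(TPP) (divalent cobalt) takes up the diazo ketone with loss of N2 as an α-keto alkyl radical bound to trivalent cobalt, which is not prone to the 1,2-hydride shift of closed-shell α-alkyl carbenoids and adds 5-exo-trig to the unsubstituted terminus C5 of the electron-poor pyronyl alkene (not to the fully substituted carbon of the other alkene) through a chair-like transition state with the C3 methyl and the C4 side chain equatorial and C4–H eclipsing the alkene to avoid A(1,3) strain, so that C6 ends trans to the side chain and cis to the C3 methyl, after which the tertiary pyronyl-stabilised C6 radical displaces cobalt at C1 (3-exo-tet) with the pyrone exo as in the E alkene, setting C1, C5 and C6 in one step; the closest known reaction type is the cobalt-porphyrin metalloradical intramolecular cyclopropanation of allyl diazoacetates and other acceptor-substituted diazo compounds.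

## Compound list

1 | pentan-3-one | CCC(=O)CC | starting material
2 | dimethyl carbonate | COC(=O)OC | starting material
3 | methyl 2-methyl-3-oxopentanoate (racemic) | CCC(=O)C(C)C(=O)OC | intermediate
4 | (E)-3-iodo-2-methylprop-2-enoic acid | OC(=O)/C(C)=C/I | starting material
5 | 1-[(E)-3-iodo-2-methylprop-2-enoyl]imidazole | O=C(/C(C)=C/I)n1ccnc1 | intermediate
6 | methyl (E)-7-iodo-2,4,6-trimethyl-3,5-dioxohept-6-enoate (epimers at C2 and C4, keto/enol mixture) | COC(=O)C(C)C(=O)C(C)C(=O)/C(C)=C/I | intermediate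
7 | 4-hydroxy-6-[(E)-1-iodoprop-1-en-2-yl]-3,5-dimethyl-2H-pyran-2-one | Cc1c(O)c(C)c(/C(C)=C/I)oc1=O | intermediate
8 | 2-[(E)-1-iodoprop-1-en-2-yl]-6-methoxy-3,5-dimethyl-4H-pyran-4-one | COc1oc(/C(C)=C/I)c(C)c(=O)c1C | intermediate
9 | 2-methylprop-2-enal (methacrolein) | CC(=C)C=O | starting material
10 | (2E,4E)-5-(6-methoxy-3,5-dimethyl-4-oxo-4H-pyran-2-yl)-2-methylhexa-2,4-dienal | COc1oc(/C(C)=C/C=C(\C)C=O)c(C)c(=O)c1C | intermediate
11 | (4R,5R,6E,8E)-5-hydroxy-9-(6-methoxy-3,5-dimethyl-4-oxo-4H-pyran-2-yl)-4,6-dimethyldeca-6,8-dien-3-one (syn aldol) | CCC(=O)[C@H](C)[C@@H](O)/C(C)=C/C=C(\C)c1oc(OC)c(C)c(=O)c1C | intermediate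
12 | propanoyl chloride | CCC(=O)Cl | starting material
13 | (4R,5R,6E,8E)-9-(6-methoxy-3,5-dimethyl-4-oxo-4H-pyran-2-yl)-4,6-dimethyl-3-oxodeca-6,8-dien-5-yl propanoate | CCC(=O)[C@H](C)[C@@H](OC(=O)CC)/C(C)=C/C=C(\C)c1oc(OC)c(C)c(=O)c1C | intermediate
14 | 13 with the ketone as its trimethylsilyl enol ether towards the ethyl group (E/Z mixture) and the propanoate as its (E)-O-trimethylsilyl ketene acetal | CC=C(O[Si](C)(C)C)[C@H](C)[C@@H](O/C(O[Si](C)(C)C)=C\C)/C(C)=C/C=C(\C)c1oc(OC)c(C)c(=O)c1C | intermediate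
15 | trimethylsilyl ester of 16 with the side-chain ketone still as its trimethylsilyl enol ether | CC=C(O[Si](C)(C)C)[C@H](C)/C=C(\C)[C@H](/C=C(\C)c1oc(OC)c(C)c(=O)c1C)[C@H](C)C(=O)O[Si](C)(C)C | intermediate
16 | (2S,3R,4E,6R)-3-[(E)-2-(6-methoxy-3,5-dimethyl-4-oxo-4H-pyran-2-yl)prop-1-en-1-yl]-2,4,6-trimethyl-7-oxonon-4-enoic acid | CCC(=O)[C@H](C)/C=C(\C)[C@H](/C=C(\C)c1oc(OC)c(C)c(=O)c1C)[C@H](C)C(=O)O | intermediate
17 | N-ethyl-N-nitrosourea | CCN(N=O)C(N)=O | starting material
18 | (2S,3R,4E,6R)-3-[(E)-2-(6-methoxy-3,5-dimethyl-4-oxo-4H-pyran-2-yl)prop-1-en-1-yl]-2,4,6-trimethyl-7-oxonon-4-enoyl chloride | CCC(=O)[C@H](C)/C=C(\C)[C@H](/C=C(\C)c1oc(OC)c(C)c(=O)c1C)[C@H](C)C(=O)Cl | intermediate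
19 | diazoethane | CC=[N+]=[N-] | intermediate
20 | (4S,5R,6E,8R)-2-diazo-5-[(E)-2-(6-methoxy-3,5-dimethyl-4-oxo-4H-pyran-2-yl)prop-1-en-1-yl]-4,6,8-trimethylundec-6-ene-3,9-dione | CCC(=O)[C@H](C)/C=C(\C)[C@H](/C=C(\C)c1oc(OC)c(C)c(=O)c1C)[C@H](C)C(=O)C(C)=[N+]=[N-] | intermediate
21 | (1S,3S,4R,5S,6S)-6-(6-methoxy-3,5-dimethyl-4-oxo-4H-pyran-2-yl)-1,3,6-trimethyl-4-[(2E,4R)-4-methyl-5-oxohept-2-en-2-yl]bicyclo[3.1.0]hexan-2-one (pyrone exo, C3 methyl cis and C4 side chain trans to the cyclopropane) | CCC(=O)[C@H](C)/C=C(\C)[C@H]1[C@H](C)C(=O)[C@@]2(C)[C@@H]1[C@]2(C)c1oc(OC)c(C)c(=O)c1C | target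

## Totals

Total step count: 10.
Longest linear sequence: 10 steps (1 → 3 → 6 → 7 → 8 → 10 → 11 → 13 → 16 → 20 → 21).

## Three steps most likely to fail

Step 10 (metalloradical bicyclization). Risks are an unreactive or H-shifting carbene radical, attack on the side-chain alkene, and loss of configuration at C6. The fallback sets out from 20 and returns at 21. Heating 20 in PhMe at 80 °C without metal lets the diazo ketone add as a 1,3-dipole across the pyronyl alkene, carbon to C5 and nitrogen to C6, to give the cis-fused 1-pyrazoline F1 (N=N bridging C1 and C6, all carbon centres as in 21). Irradiation at 350 nm and −20 °C then extrudes N2, and the 1,3-diradical collapses to 21.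

Step 8 (Ireland–Claisen with the ketone masked in the flask). Risks are β-elimination of propanoate from a wrongly placed ketone enolate and deprotonation of the pyronyl diene. The fallback sets out from 11 and returns at 16. Evans–Tishchenko reduction of 11 with propanal and catalytic SmI2 reduces the ketone to the 1,3-anti carbinol and delivers the propanoyl group to the allylic oxygen, giving (3S,4S,5R,6E,8E)-3-hydroxy-4,6-dimethyl-9-Pyr-deca-6,8-dien-5-yl propanoate F2. Ireland–Claisen rearrangement of F2 (LiN(iPr)2, Me3SiCl, THF, −78 °C → 45 °C; 1 M HCl), with the hydroxyl silylated in the flask, gives (2S,3R,4E,6R,7S)-7-hydroxy-2,4,6-trimethyl-3-[(E)-2-Pyr-prop-1-en-1-yl]non-4-enoic acid F3. Dess–Martin oxidation of F3 gives 16.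

Step 5 (Heck coupling with methacrolein). Risks are the exo-methylene isomer from β-hydride elimination into the methyl group and polymerisation of the enal. The fallback sets out from 8 and returns at 10. Reductive carbonylation of 8 (Pd(PPh3)4, CO 1 atm, Bu3SnH, THF, 50 °C) gives (E)-3-Pyr-but-2-enal F4. Wittig olefination of F4 with 2-(triphenylphosphoranylidene)propanal (PhMe, 80 °C) gives 10, E-selectively as expected for a stabilised ylide.

## Further compounds

F1 | step 10 | cis-fused 1-pyrazoline: 3,3a,4,5-tetrahydrocyclopenta[c]pyrazol-6(6aH)-one carrying 3-Pyr, 3,5,6a-trimethyl and the 4-[(2E,4R)-4-methyl-5-oxohept-2-en-2-yl] group, carbon centres as in 21 | CCC(=O)[C@H](C)/C=C(\C)[C@H]1[C@H](C)C(=O)[C@@]2(C)[C@@H]1[C@](C)(c1oc(OC)c(C)c(=O)c1C)N=N2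
F2 | step 8 | (3S,4S,5R,6E,8E)-3-hydroxy-9-(6-methoxy-3,5-dimethyl-4-oxo-4H-pyran-2-yl)-4,6-dimethyldeca-6,8-dien-5-yl propanoate | CC[C@H](O)[C@H](C)[C@@H](OC(=O)CC)/C(C)=C/C=C(\C)c1oc(OC)c(C)c(=O)c1C
F3 | step 8 | (2S,3R,4E,6R,7S)-7-hydroxy-3-[(E)-2-(6-methoxy-3,5-dimethyl-4-oxo-4H-pyran-2-yl)prop-1-en-1-yl]-2,4,6-trimethylnon-4-enoic acid | CC[C@H](O)[C@H](C)/C=C(\C)[C@H](/C=C(\C)c1oc(OC)c(C)c(=O)c1C)[C@H](C)C(=O)O
F4 | step 5 | (E)-3-(6-methoxy-3,5-dimethyl-4-oxo-4H-pyran-2-yl)but-2-enal | COc1oc(/C(C)=C/C=O)c(C)c(=O)c1C
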